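**Assumption:** the target has no stereocentre (it is achiral), so no enantiocontrol is needed; it is made as the free hydrogen sulfate, as drawn.

**Retrosynthetic overview**
1. S–O disconnection: the target comes from chemoselective O-sulfation of the primary alcohol of 2-(2,3-dibromo-4,5-dihydroxyphenyl)ethanol.
2. The catechol comes from the corresponding guaiacol by chelation-assisted O-demethylation.
3. The two adjacent C–Br bonds come from double electrophilic bromination of commercial homovanillyl alcohol (OH directs ortho, OMe directs para).
4. No ring is formed; the benzene ring and the C2 side chain are bought in the starting material.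

**Route**

Step 1
Reactants: 1 homovanillyl alcohol [4-(2-hydroxyethyl)-2-methoxyphenol]
Product: 2 2-(2,3-dibromo-4-hydroxy-5-methoxyphenyl)ethanol
Conditions: NBS (2.05 equiv), MeCN, 0 °C → rt, dark
Reagents that add atoms: N-bromosuccinimide, O=C1CCC(=O)N1Br
Why: Double electrophilic aromatic bromination (SEAr) in which the free phenol directs one bromine ortho to itself and the methoxy group directs the other para to itself, two adjacent positions, while the remaining site between OMe and the side chain is the least activated, so two equivalents stop at the 2,3-dibromo pattern with no stereocentre formed.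

Step 2
Reactants: 2 2-(2,3-dibromo-4-hydroxy-5-methoxyphenyl)ethanol
Product: 3 2-(2,3-dibromo-4,5-dihydroxyphenyl)ethanol
Conditions: AlCl3 (3.5 equiv), pyridine (10 equiv), CH2Cl2, reflux, Ar; then 2 M HCl, 0 °C
Reagents that add atoms: none
Why: Chelation-assisted Lewis-acid ether cleavage (aluminium chloride–pyridine demethylation of an o-hydroxyanisole) in which the aluminium phenoxide binds the neighbouring methoxy oxygen so chloride removes the methyl group by SN2, while the aryl bromides and the primary alcohol (an inert aluminium alkoxide, not converted to a halide as BBr3 could do) survive.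

Step 3
Reactants: 3 2-(2,3-dibromo-4,5-dihydroxyphenyl)ethanol
Product: 5 2-(2,3-dibromo-4,5-dihydroxyphenyl)ethyl hydrogen sulfate, via triethylammonium sulfate salt 4 (not isolated)
Conditions: SO3·NEt3 (1.2 equiv), pyridine, rt, Ar; then H2O, Dowex 50W-X8 (H+ form), 0–5 °C, lyophilise
Reagents that add atoms: sulfur trioxide–triethylamine complex, CC[N+](CC)(CC)S(=O)(=O)[O-]
Why: Chemoselective O-sulfation with a mild amine–SO3 complex, in which the primary alkanol is a far better neutral nucleophile than the hindered, electron-poor brominated catechol hydroxyls (which need phenoxide formation to react), so about one equivalent gives only the alkyl sulfate, and cation exchange on an acidic resin then gives the free hydrogen sulfate.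

**Compound list**
1 | homovanillyl alcohol, 4-(2-hydroxyethyl)-2-methoxyphenol | COc1cc(CCO)ccc1O | starting material
2 | 2-(2,3-dibromo-4-hydroxy-5-methoxyphenyl)ethanol | COc1cc(CCO)c(Br)c(Br)c1O | intermediate
3 | 2-(2,3-dibromo-4,5-dihydroxyphenyl)ethanol | OCCc1cc(O)c(O)c(Br)c1Br | intermediate
4 | triethylammonium 2-(2,3-dibromo-4,5-dihydroxyphenyl)ethyl sulfate | CC[NH+](CC)CC.[O-]S(=O)(=O)OCCc1cc(O)c(O)c(Br)c1Br | intermediate
5 | 2-(2,3-dibromo-4,5-dihydroxyphenyl)ethyl hydrogen sulfate | O=S(=O)(O)OCCc1cc(O)c(O)c(Br)c1Br | target

**Total step count:** 3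
**Longest linear sequence:** 3 steps (1 → 2 → 3 → 5)

**Steps most likely to fail, with fallbacks**

Step 3 (most risky: partial sulfation of a phenol, or mixtures). The fallback is a protecting-group route that sets out from 3. TBSCl and imidazole in DMF silylate all three hydroxyls to give tert-butyl{2-[2,3-dibromo-4,5-bis(tert-butyldimethylsilyloxy)phenyl]ethoxy}dimethylsilane F5. PPTS in MeOH at rt then cleaves only the acid-labile primary alkyl silyl ether, leaving the more acid-stable aryl silyl ethers, to give 2-[2,3-dibromo-4,5-bis(tert-butyldimethylsilyloxy)phenyl]ethanol F6. Now the only free hydroxyl is the primary one, and SO3·NEt3 in DMF gives triethylammonium 2-[2,3-dibromo-4,5-bis(tert-butyldimethylsilyloxy)phenyl]ethyl sulfate F7. Et3N·3HF in MeCN removes both aryl silyl groups without touching the sulfate or the aryl bromides. The fallback comes back to the route at 4, which is passed through the acidic resin to 5 as in step 3.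

Step 1 (over-bromination to the tribromide, or an inseparable isomer mixture). The fallback is a stepwise bromination with a switch of directing group, setting out from 1. Ac2O in pyridine acetylates both hydroxyls to give 4-(2-acetoxyethyl)-2-methoxyphenyl acetate F1. With the phenol masked, only the methoxy group directs, and Br2/NaOAc in AcOH brominates para to it to give 2-(4-acetoxy-2-bromo-5-methoxyphenyl)ethyl acetate F2. K2CO3 in MeOH removes both acetates to give 2-(2-bromo-4-hydroxy-5-methoxyphenyl)ethanol F3. One equivalent of NBS in MeCN then brominates the only open position ortho to the freed phenol, and the fallback comes back to the route at 2.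

Step 2 (sluggish demethylation on a ring without an electron-withdrawing group, or trouble from the free alcohol). The fallback is an oxidative demethylation that sets out from 2. NaIO4 in aqueous AcOH/EtOAc at 0 °C (periodate oxidation of a guaiacol) expels the methyl group as methanol and gives 3,4-dibromo-5-(2-hydroxyethyl)cyclohexa-3,5-diene-1,2-dione F4. This o-quinone is reduced at once in the same flask with aqueous Na2S2O4, and the fallback comes back to the route at 3.

**Further compounds**
F1 | step 1 | 4-(2-acetoxyethyl)-2-methoxyphenyl acetate | COc1cc(CCOC(C)=O)ccc1OC(C)=O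
F2 | step 1 | 2-(4-acetoxy-2-bromo-5-methoxyphenyl)ethyl acetate | COc1cc(CCOC(C)=O)c(Br)cc1OC(C)=O
F3 | step 1 | 2-(2-bromo-4-hydroxy-5-methoxyphenyl)ethanol | COc1cc(CCO)c(Br)cc1O
F4 | step 2 | 3,4-dibromo-5-(2-hydroxyethyl)cyclohexa-3,5-diene-1,2-dione | O=C1C(=O)C(Br)=C(Br)C(CCO)=C1
F5 | step 3 | tert-butyl{2-[2,3-dibromo-4,5-bis(tert-butyldimethylsilyloxy)phenyl]ethoxy}dimethylsilane | CC(C)(C)[Si](C)(C)OCCc1cc(O[Si](C)(C)C(C)(C)C)c(O[Si](C)(C)C(C)(C)C)c(Br)c1Br
F6 | step 3 | 2-[2,3-dibromo-4,5-bis(tert-butyldimethylsilyloxy)phenyl]ethanol | OCCc1cc(O[Si](C)(C)C(C)(C)C)c(O[Si](C)(C)C(C)(C)C)c(Br)c1Br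
F7 | step 3 | triethylammonium 2-[2,3-dibromo-4,5-bis(tert-butyldimethylsilyloxy)phenyl]ethyl sulfate | CC[NH+](CC)CC.[O-]S(=O)(=O)OCCc1cc(O[Si](C)(C)C(C)(C)C)c(O[Si](C)(C)C(C)(C)C)c(Br)c1Br
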